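**Plan**

- Retrosynthesis: in each oxane (O1, C2 bearing the cyclopentyl, C3, C4, C5 bearing the exocyclic alkene, C6) the C3–C4 and O1–C6 bonds are cut. This leaves a C8 core, 2,7-bis(chloromethyl)octa-1,7-diene-3,6-diol, esterified on both carbinols by a β-hydroxy acid.
- Enabling feature: C4–C5(=CH–chain)–C6 of each oxane is a 2-(oxymethyl)allyl unit. An acyloxy group on the exocyclic CH makes it a secondary allyl β-hydroxy ester whose α-carbon is C3 and whose carbinol is C2, so a [3,3] shift delivers C3 to C4, fixes the (Z)-alkene in a chair, and frees O1 to displace chloride at C6.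
- Further cuts: the core at its two carbinol–vinyl bonds (one succinaldehyde plus two 2-lithioallyl units), the β-hydroxy acid at its carbonyl carbon (epoxide plus CO), the cyclopentane at the carbinol–CH(isopropenyl) bond (carbonyl-ene).
- Forward: (S)-malate → alkylation → ene cyclopentanol → epoxide → β-lactone; core diol; double acylation; double rearrangement/etherification closes both oxanes and sets both alkenes; double decarboxylation; desilylation.
- Stereochemistry: oxane C2 from (S)-malate; the adjacent ring carbon from anti-selective dianion alkylation; carbinol and isopropenyl carbons from the ene transition state; alkene geometry from the Claisen chair. The ester tether leaves CO2H on C3, removed by Barton decarboxylation.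

Key step: step 16

Remark: 5-iodo-2-methylpent-2-ene is taken as purchased; it is otherwise one NaI exchange from the commercial bromide.
Remark: Cyp stands for the 2-[(tert-butyldimethylsilyl)oxy]-3-(prop-1-en-2-yl)cyclopentyl group made in step 6, attached through C1, silyloxy cis to isopropenyl and trans to the C1 substituent, absolute configuration unchanged from there on.
Remark: the C8 core diol forms as a mixture of meso and racemic forms, so its esters are diastereomer mixtures; the core carbinol centers are erased in step 16 and the epimeric C3 carboxyl centers in step 17, so all isomers converge.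
Remark: from step 12 on every intermediate carries two like ends. Step 12 consumes two molecules of 14 per molecule of 16, step 13 two molecules of 12 per molecule of 18, and steps 14–18 act on both ends at once.

**Route**

Step 1
Reactants: 1 dimethyl (S)-malate; 2 5-iodo-2-methylpent-2-ene
Product: 3 dimethyl (2S,3R)-2-hydroxy-3-(4-methylpent-3-en-1-yl)butanedioate
Conditions: LiN(iPr)2 (2.2 equiv), THF, −78 → −20 °C; then 2, DMPU, −78 → 0 °C
Reagents that add atoms: none
Why: Fráter–Seebach alkylation: the chelated lithium alkoxide–enolate dianion should be alkylated anti to the C2 oxygen, setting the (3R) center next to the (2S) carbinol carried from malate, with DMPU helping the unactivated primary iodide.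

Step 2
Reactants: 3 dimethyl (2S,3R)-2-hydroxy-3-(4-methylpent-3-en-1-yl)butanedioate
Product: 4 methyl (2R,3S)-3,4-dihydroxy-2-(4-methylpent-3-en-1-yl)butanoate
Conditions: BH3·SMe2 (1.05 equiv), NaBH4 (5 mol %), THF, 0 °C → rt; MeOH
Reagents that add atoms: none
Why: Hydroxyl-directed borane reduction of an α-hydroxy ester: the alkoxyborane formed at the free hydroxyl should deliver hydride through a five-membered chelate to the neighbouring ester only, faster than the distal ester or the trisubstituted alkene reacts, and no stereocenter is touched.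

Step 3
Reactants: 4 methyl (2R,3S)-3,4-dihydroxy-2-(4-methylpent-3-en-1-yl)butanoate
Product: 5 methyl (2R)-2-[(4S)-2,2-dimethyl-1,3-dioxolan-4-yl]-6-methylhept-5-enoate
Conditions: Me2C(OMe)2, pyridinium p-toluenesulfonate (cat.), CH2Cl2, rt
Reagents that add atoms: 2,2-dimethoxypropane COC(C)(C)OC
Why: Acid-catalysed transketalization (acetonide formation) should cap the 1,2-diol faster than the γ-hydroxy ester lactonizes, leaving both stereocenters untouched.

Step 4
Reactants: 5 methyl (2R)-2-[(4S)-2,2-dimethyl-1,3-dioxolan-4-yl]-6-methylhept-5-enoate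
Product: 6 (2R)-2-[(4S)-2,2-dimethyl-1,3-dioxolan-4-yl]-6-methylhept-5-enal
Conditions: iBu2AlH (1.1 equiv), CH2Cl2, −78 °C; MeOH, aq. KNaC4H4O6
Reagents that add atoms: none
Why: Partial ester reduction with iBu2AlH at −78 °C should stop at the aluminium hemiacetal, which gives the aldehyde only on work-up, so the α-stereocenter never meets base.

Step 5
Reactants: 6 (2R)-2-[(4S)-2,2-dimethyl-1,3-dioxolan-4-yl]-6-methylhept-5-enal
Product: 7 (1S,2S,5R)-2-[(4S)-2,2-dimethyl-1,3-dioxolan-4-yl]-5-(prop-1-en-2-yl)cyclopentan-1-ol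
Conditions: Me2AlCl (1.1 equiv), CH2Cl2, −78 → −40 °C
Reagents that add atoms: none
Why: Lewis-acid-promoted intramolecular carbonyl-ene reaction (type 1): the Al-bound aldehyde is attacked by the trisubstituted alkene in a cis-fused bicyclic transition state in which a methyl hydrogen passes to oxygen, which should place hydroxyl and isopropenyl cis, while the dioxolanyl group on the α-carbon should sit on the convex face anti to the Al-bound oxygen and so end trans to the hydroxyl.

Step 6
Reactants: 7 (1S,2S,5R)-2-[(4S)-2,2-dimethyl-1,3-dioxolan-4-yl]-5-(prop-1-en-2-yl)cyclopentan-1-ol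
Product: 8 tert-butyldimethylsilyl ether of 7 at the ring hydroxyl (configuration unchanged)
Conditions: tert-butyldimethylsilyl triflate, 2,6-lutidine, CH2Cl2, −78 → 0 °C
Reagents that add atoms: tert-butyldimethylsilyl trifluoromethanesulfonate CC(C)(C)[Si](C)(C)OS(=O)(=O)C(F)(F)F
Why: Silylation with the silyl triflate and a hindered base is the standard protection of a flanked secondary alcohol and should leave the dioxolane intact at low temperature.

Step 7
Reactants: 8 tert-butyldimethylsilyl ether of 7
Product: 9 (1S)-1-Cyp-ethane-1,2-diol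
Conditions: pyridinium p-toluenesulfonate (cat.), MeOH, 40 °C
Reagents that add atoms: none
Why: Transketalization to methanol under mild acid should release the terminal 1,2-diol while the hindered secondary silyl ether and the alkene survive.

Step 8
Reactants: 9 (1S)-1-Cyp-ethane-1,2-diol
Product: 11 (2S)-2-Cyp-oxirane, via primary monotosylate 10 (not isolated)
Conditions: NaH (2.2 equiv), 1-(p-toluenesulfonyl)imidazole (1.05 equiv), THF, 0 °C → rt
Reagents that add atoms: none
Why: Selective sulfonylation of the primary alkoxide followed by intramolecular Williamson closure (3-exo-tet) by the secondary alkoxide should give the epoxide with retention at the carbinol carbon, whose C–O bond is never broken.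

Step 9
Reactants: 11 (2S)-2-Cyp-oxirane
Product: 12 (4R)-4-Cyp-oxetan-2-one
Conditions: CO (60 bar), [(salph)Al(THF)2][Co(CO)4] (2 mol %; salph = dianion of N,N′-bis(3,5-di-tert-butylsalicylidene)-1,2-phenylenediamine), THF, 50 °C
Reagents that add atoms: carbon monoxide [C-]#[O+]
Why: Ring-expanding carbonylation of an epoxide with a Lewis acid/[Co(CO)4]− ion pair: cobaltate opens the Al-activated epoxide at the CH2 carbon, CO inserts and the alkoxide closes on the acyl cobalt, so the β-lactone should form with the configured C–O bond untouched.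

Step 10
Reactants: 13 2,3-dibromoprop-1-ene
Product: 14 1-{[(2-bromoprop-2-en-1-yl)oxy]methyl}-4-methoxybenzene
Conditions: 4-methoxybenzyl alcohol, NaH, THF, 0 °C → rt
Reagents that add atoms: 4-methoxybenzyl alcohol COc1ccc(CO)cc1
Why: Williamson ether synthesis: the alkoxide should displace only the allylic bromide, the vinylic bromide being inert to SN2.

Step 11
Reactants: 15 2,5-dimethoxytetrahydrofuran
Product: 16 succinaldehyde (butanedial)
Conditions: H2O, 90 °C; extraction and distillation, used at once
Reagents that add atoms: water O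
Why: Hydrolysis of the cyclic bis-acetal in hot water unmasks the dialdehyde, which is distilled and used immediately to avoid oligomerization.

Step 12
Reactants: 14 1-{[(2-bromoprop-2-en-1-yl)oxy]methyl}-4-methoxybenzene (2.2 equiv); 16 succinaldehyde (1.0 equiv)
Product: 18 2,7-bis{[(4-methoxybenzyl)oxy]methyl}octa-1,7-diene-3,6-diol, via 2-lithioallyl ether 17 (not isolated)
Conditions: 14 (2.2 equiv), t-BuLi (4.4 equiv), Et2O, −78 °C; then 16 (1.0 equiv), −78 → 0 °C; aq. NH4Cl
Reagents that add atoms: none
Why: Bromine–lithium exchange gives the 2-lithioallyl ether, two molecules of which add 1,2 to the two aldehyde groups of one molecule of succinaldehyde (the second after the intermediate lactolate reopens on warming), so the bis(allylic alcohol) should form with two uncontrolled carbinol centers, which is harmless because step 16 destroys them.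

Step 13
Reactants: 12 (4R)-4-Cyp-oxetan-2-one (2.1 equiv); 18 2,7-bis{[(4-methoxybenzyl)oxy]methyl}octa-1,7-diene-3,6-diol (1.0 equiv)
Product: 19 2,7-bis{[(4-methoxybenzyl)oxy]methyl}octa-1,7-diene-3,6-diyl bis[(3R)-3-Cyp-3-hydroxypropanoate]
Conditions: 18 (1.0 equiv), NaN(SiMe3)2 (2.05 equiv), THF, −78 °C; 12 (2.1 equiv), −78 → −40 °C; AcOH
Reagents that add atoms: none
Why: Alcoholysis of a β-lactone by alkoxide proceeds by acyl–oxygen cleavage driven by ring strain, so each of the two secondary alkoxides of the core should be acylated by one molecule of the lactone and the β-hydroxyl released with its configuration unchanged.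

Step 14
Reactants: 19 bis(4-methoxybenzyl) ether bis(β-hydroxy ester)
Product: 20 2,7-bis(hydroxymethyl)octa-1,7-diene-3,6-diyl bis[(3R)-3-Cyp-3-hydroxypropanoate]
Conditions: 2,3-dichloro-5,6-dicyano-1,4-benzoquinone (2.4 equiv), CH2Cl2/pH 7 buffer, 0 °C
Reagents that add atoms: none
Why: Oxidative cleavage of 4-methoxybenzyl ethers goes through the benzylic cation and should free the two primary allylic alcohols without touching silyl ethers, esters or the secondary hydroxyls.

Step 15
Reactants: 20 2,7-bis(hydroxymethyl)octa-1,7-diene-3,6-diyl bis[(3R)-3-Cyp-3-hydroxypropanoate]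
Product: 21 2,7-bis(chloromethyl)octa-1,7-diene-3,6-diyl bis[(3R)-3-Cyp-3-hydroxypropanoate]
Conditions: N-chlorosuccinimide (2.6 equiv), Me2S (3.0 equiv), CH2Cl2, −20 → 0 °C
Reagents that add atoms: N-chlorosuccinimide O=C1CCC(=O)N1Cl
Why: Corey–Kim chlorination: the alkoxysulfonium ion of an allylic alcohol is displaced by chloride, whereas those of the non-allylic secondary β-hydroxyls are not and return the alcohols on work-up, so only the two primary allylic positions should be chlorinated, one equivalent of reagent serving each.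

Step 16
Reactants: 21 2,7-bis(chloromethyl)octa-1,7-diene-3,6-diyl bis[(3R)-3-Cyp-3-hydroxypropanoate]
Product: 23 (5Z,5′Z)-5,5′-(butane-1,4-diylidene)bis(2-Cyp-oxane-3-carboxylic acid), via tetralithium bis(hydroxy carboxylate) 22 (not isolated)
Conditions: LiN(iPr)2 (4.4 equiv), THF, 0.005 M, −78 °C → rt → 65 °C; then 1 M HCl
Reagents that add atoms: none
Why: Proposed new method: two equivalents of base per ester give the chelated alkoxide–enolate dianion, which should undergo the ester-enolate [3,3] shift through a chair with the core chain on the carbinol carbon equatorial, so the C3–C4 bond forms at the former =CH2 terminus and the new trisubstituted alkene has the chain trans to C4 and cis to CH2Cl, the (Z) geometry of the target, as in the classic Claisen route from 2-substituted secondary allylic alcohols. The closest known reactions are the dianionic ester-enolate (Ireland-type) Claisen rearrangement of allyl β-hydroxy esters and the intramolecular Williamson etherification; new is only their coupling in one flask. The shift leaves the lithium alkoxide O1 five bonds from the allylic chloride, and it should close each oxane by 6-exo-tet SN2 at C6 without touching the alkene. No stereocenter of the target is made here: C2 is carried from step 1, the core carbinol centers are destroyed, and the uncontrolled C3 carboxyl center is removed in step 17. The step needs the shift to outrun C-alkylation of the enolate by an allylic chloride, in a second molecule or in its own ester (6-enolendo closure to a δ-lactone), and the alkoxide to outrun the carboxylate at C6. High dilution, the low SN2 reactivity of a chelated lithium β-oxido enolate toward allylic chlorides in THF without a polar additive (step 1 needs an iodide and DMPU for the same kind of dianion), the resistance of the dianion to β-elimination and retro-aldol cleavage, and the much higher nucleophilicity of alkoxide over carboxylate should secure this.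

Step 17
Reactants: 23 (5Z,5′Z)-5,5′-(butane-1,4-diylidene)bis(2-Cyp-oxane-3-carboxylic acid)
Product: 25 (5Z,5′Z)-5,5′-(butane-1,4-diylidene)bis(2-Cyp-oxane), via bis(thiohydroxamate ester) 24 (not isolated)
Conditions: N-hydroxypyridine-2-thione, dicyclohexylcarbodiimide, 4-(dimethylamino)pyridine (cat.), CH2Cl2, dark, 0 °C → rt; then t-BuSH, hν (tungsten lamp), benzene, 10 °C
Reagents that add atoms: none
Why: Barton reductive decarboxylation: photolysis of the thiohydroxamate esters gives carboxyl radicals that lose CO2, and the secondary C3 radicals should take hydrogen from the thiol faster than they add to the neighbouring alkenes, which removes both helper carboxyl groups and the uncontrolled C3 centers.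

Step 18
Reactants: 25 (5Z,5′Z)-5,5′-(butane-1,4-diylidene)bis(2-Cyp-oxane)
Product: 26 testudinariol A
Conditions: Bu4NF, THF, rt → 50 °C
Reagents that add atoms: none
Why: Fluoride-mediated desilylation of the two secondary silyl ethers should release the cyclopentanols without touching the alkenes or the oxanes.

**Compound list**

1 | dimethyl (S)-malate | COC(=O)C[C@H](O)C(=O)OC | starting material
2 | 5-iodo-2-methylpent-2-ene | CC(C)=CCCI | starting material
3 | dimethyl (2S,3R)-2-hydroxy-3-(4-methylpent-3-en-1-yl)butanedioate | CC(C)=CCC[C@H]([C@H](O)C(=O)OC)C(=O)OC | intermediate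
4 | methyl (2R,3S)-3,4-dihydroxy-2-(4-methylpent-3-en-1-yl)butanoate | CC(C)=CCC[C@H]([C@H](O)CO)C(=O)OC | intermediate
5 | methyl (2R)-2-[(4S)-2,2-dimethyl-1,3-dioxolan-4-yl]-6-methylhept-5-enoate | CC(C)=CCC[C@H]([C@H]1COC(C)(C)O1)C(=O)OC | intermediate
6 | (2R)-2-[(4S)-2,2-dimethyl-1,3-dioxolan-4-yl]-6-methylhept-5-enal | CC(C)=CCC[C@H]([C@H]1COC(C)(C)O1)C=O | intermediate
7 | (1S,2S,5R)-2-[(4S)-2,2-dimethyl-1,3-dioxolan-4-yl]-5-(prop-1-en-2-yl)cyclopentan-1-ol | C=C(C)[C@H]1CC[C@H]([C@H]2COC(C)(C)O2)[C@H]1O | intermediate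
8 | tert-butyldimethylsilyl ether of 7 | C=C(C)[C@H]1CC[C@H]([C@H]2COC(C)(C)O2)[C@H]1O[Si](C)(C)C(C)(C)C | intermediate
9 | (1S)-1-Cyp-ethane-1,2-diol | C=C(C)[C@H]1CC[C@H]([C@H](O)CO)[C@H]1O[Si](C)(C)C(C)(C)C | intermediate
10 | primary p-toluenesulfonate of 9 | C=C(C)[C@H]1CC[C@H]([C@H](O)COS(=O)(=O)c2ccc(C)cc2)[C@H]1O[Si](C)(C)C(C)(C)C | intermediate
11 | (2S)-2-Cyp-oxirane | C=C(C)[C@H]1CC[C@H]([C@H]2CO2)[C@H]1O[Si](C)(C)C(C)(C)C | intermediate
12 | (4R)-4-Cyp-oxetan-2-one | C=C(C)[C@H]1CC[C@H]([C@H]2CC(=O)O2)[C@H]1O[Si](C)(C)C(C)(C)C | intermediate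
13 | 2,3-dibromoprop-1-ene | C=C(Br)CBr | starting material
14 | 1-{[(2-bromoprop-2-en-1-yl)oxy]methyl}-4-methoxybenzene | C=C(Br)COCc1ccc(OC)cc1 | intermediate
15 | 2,5-dimethoxytetrahydrofuran (cis/trans mixture) | COC1CCC(OC)O1 | starting material
16 | succinaldehyde | O=CCCC=O | intermediate
17 | {3-[(4-methoxybenzyl)oxy]prop-1-en-2-yl}lithium | [Li]C(=C)COCc1ccc(OC)cc1 | intermediate
18 | 2,7-bis{[(4-methoxybenzyl)oxy]methyl}octa-1,7-diene-3,6-diol (meso and racemic) | C=C(COCc1ccc(OC)cc1)C(O)CCC(O)C(=C)COCc1ccc(OC)cc1 | intermediate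
19 | 2,7-bis{[(4-methoxybenzyl)oxy]methyl}octa-1,7-diene-3,6-diyl bis[(3R)-3-Cyp-3-hydroxypropanoate] | C=C(C)[C@H]1CC[C@H]([C@H](O)CC(=O)OC(CCC(OC(=O)C[C@@H](O)[C@H]2CC[C@H](C(=C)C)[C@@H]2O[Si](C)(C)C(C)(C)C)C(=C)COCc3ccc(OC)cc3)C(=C)COCc4ccc(OC)cc4)[C@H]1O[Si](C)(C)C(C)(C)C | intermediate
20 | 2,7-bis(hydroxymethyl)octa-1,7-diene-3,6-diyl bis[(3R)-3-Cyp-3-hydroxypropanoate] | C=C(C)[C@H]1CC[C@H]([C@H](O)CC(=O)OC(CCC(OC(=O)C[C@@H](O)[C@H]2CC[C@H](C(=C)C)[C@@H]2O[Si](C)(C)C(C)(C)C)C(=C)CO)C(=C)CO)[C@H]1O[Si](C)(C)C(C)(C)C | intermediate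
21 | 2,7-bis(chloromethyl)octa-1,7-diene-3,6-diyl bis[(3R)-3-Cyp-3-hydroxypropanoate] | C=C(C)[C@H]1CC[C@H]([C@H](O)CC(=O)OC(CCC(OC(=O)C[C@@H](O)[C@H]2CC[C@H](C(=C)C)[C@@H]2O[Si](C)(C)C(C)(C)C)C(=C)CCl)C(=C)CCl)[C@H]1O[Si](C)(C)C(C)(C)C | intermediate
22 | (4Z,8Z)-4,9-bis(chloromethyl)-2,11-bis[Cyp(hydroxy)methyl]dodeca-4,8-dienedioic acid, carbinol configuration as in 21 (formed as its tetralithium salt) | C=C(C)[C@H]1CC[C@H]([C@H](O)C(C(=O)O)C/C(CCl)=C/CC/C=C(CCl)/CC(C(=O)O)[C@@H](O)[C@H]2CC[C@H](C(=C)C)[C@@H]2O[Si](C)(C)C(C)(C)C)[C@H]1O[Si](C)(C)C(C)(C)C | intermediate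
23 | (5Z,5′Z)-5,5′-(butane-1,4-diylidene)bis(2-Cyp-oxane-3-carboxylic acid), C2 as in the target, C3 epimers | C=C(C)[C@H]1CC[C@H]([C@H]2C(C(=O)O)C/C(=C/CC/C=C3/CC(C(=O)O)[C@H]([C@H]4CC[C@H](C(=C)C)[C@@H]4O[Si](C)(C)C(C)(C)C)OC3)CO2)[C@H]1O[Si](C)(C)C(C)(C)C | intermediate
24 | bis(2-thioxopyridin-1(2H)-yl) ester of 23 | C=C(C)[C@H]1CC[C@H]([C@H]2C(C(=O)ON5C=CC=CC5=S)C/C(=C/CC/C=C3/CC(C(=O)ON6C=CC=CC6=S)[C@H]([C@H]4CC[C@H](C(=C)C)[C@@H]4O[Si](C)(C)C(C)(C)C)OC3)CO2)[C@H]1O[Si](C)(C)C(C)(C)C | intermediate
25 | (5Z,5′Z)-5,5′-(butane-1,4-diylidene)bis(2-Cyp-oxane) (bis-silyl ether of the target) | C=C(C)[C@H]1CC[C@H]([C@H]2CC/C(=C/CC/C=C3/CC[C@H]([C@H]4CC[C@H](C(=C)C)[C@@H]4O[Si](C)(C)C(C)(C)C)OC3)CO2)[C@H]1O[Si](C)(C)C(C)(C)C | intermediate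
26 | testudinariol A | C=C(C)[C@H]1CC[C@H]([C@H]2CC/C(=C/CC/C=C3/CC[C@H]([C@H]4CC[C@H](C(=C)C)[C@@H]4O)OC3)CO2)[C@H]1O | target

**Step count and risks**

Total step count: 18. Longest linear sequence: 15 (steps 1–9, then 13–18).

Step 16 (proposed new method). The enolate may be C-alkylated by an allylic chloride, of a second molecule or of its own ester, before the [3,3] shift. The sequence may also stop after the shift with the alkoxide not alkylated, giving oligomers or uncyclized acid. The fallback uses known reactions through a neutral silyl ketene acetal, sets out from 21 and returns at 23. Both β-hydroxyls of 21 are silylated (Et3SiCl, imidazole, CH2Cl2) to give the bis(triethylsilyl) ether of 21 F1. Ireland–Claisen rearrangement through the bis(silyl ketene acetal) (LiN(SiMe3)2, Me3SiCl, Et3N, THF, −78 → 50 °C, then aqueous acid) should give, under the same chair control, the (4Z,8Z)-bis(β-triethylsilyloxy acid) dichloride F2. HF·pyridine removes the triethylsilyl groups to give 22, here isolated as the free hydroxy acid, and KOC(CH3)3 (4.4 equiv) in THF closes both oxanes to 23.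

Step 5. Facial selectivity with respect to the α-stereocenter may be poor if aluminium bridges the carbonyl and a dioxolane oxygen, which would put the hydroxyl cis to the side chain, and the Lewis acid may open the dioxolane. The fallback replaces the ene reaction by a nickel-catalysed alkylative cyclization of an allenyl aldehyde; it sets out from 1 and returns at 7. Compound 1 is alkylated as in step 1 with 5-iodopenta-1,2-diene F3 (from penta-3,4-dien-1-ol, I2, PPh3, imidazole) to dimethyl (2S,3R)-2-hydroxy-3-(penta-3,4-dien-1-yl)butanedioate F4. Directed borane reduction gives methyl (2R,3S)-3,4-dihydroxy-2-(penta-3,4-dien-1-yl)butanoate F5, acetonide formation gives methyl (2R)-2-[(4S)-2,2-dimethyl-1,3-dioxolan-4-yl]hepta-5,6-dienoate F6, and iBu2AlH gives (2R)-2-[(4S)-2,2-dimethyl-1,3-dioxolan-4-yl]hepta-5,6-dienal F7. With Ni(cod)2 (10 mol %) and Me2Zn in THF at 0 °C, oxidative cyclization of the aldehyde with the proximal allene double bond, methyl transfer to the central allene carbon and reductive elimination should give 7 with hydroxyl cis to isopropenyl.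

Step 1. SN2 at the unactivated primary iodide may be slow, and the basic dianion may instead remove HI from the homoallylic iodide to give the diene. The fallback uses a reactive allylic electrophile and builds the chain afterwards; it sets out from 1 and returns at 5. Alkylation with allyl bromide gives dimethyl (2S,3R)-2-hydroxy-3-(prop-2-en-1-yl)butanedioate F8. Directed borane reduction gives methyl (2R,3S)-2-allyl-3,4-dihydroxybutanoate F9, and acetonide formation gives methyl (2R)-2-[(4S)-2,2-dimethyl-1,3-dioxolan-4-yl]pent-4-enoate F10. Hydroboration with 9-borabicyclo[3.3.1]nonane and oxidation with NaBO3·4H2O gives methyl (2R)-2-[(4S)-2,2-dimethyl-1,3-dioxolan-4-yl]-5-hydroxypentanoate F11, and Dess–Martin oxidation gives methyl (2R)-2-[(4S)-2,2-dimethyl-1,3-dioxolan-4-yl]-5-oxopentanoate F12. Wittig reaction with Ph3P=C(CH3)2 at −78 °C then gives 5.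

Further compounds
F1 | step 16 | bis(triethylsilyl) ether of 21 at the two β-hydroxyls | C=C(C)[C@H]1CC[C@H]([C@H](O[Si](CC)(CC)CC)CC(=O)OC(CCC(OC(=O)C[C@@H](O[Si](CC)(CC)CC)[C@H]2CC[C@H](C(=C)C)[C@@H]2O[Si](C)(C)C(C)(C)C)C(=C)CCl)C(=C)CCl)[C@H]1O[Si](C)(C)C(C)(C)C
F2 | step 16 | (4Z,8Z)-4,9-bis(chloromethyl)-2,11-bis[Cyp(triethylsilyloxy)methyl]dodeca-4,8-dienedioic acid | C=C(C)[C@H]1CC[C@H]([C@H](O[Si](CC)(CC)CC)C(C(=O)O)C/C(CCl)=C/CC/C=C(CCl)/CC(C(=O)O)[C@@H](O[Si](CC)(CC)CC)[C@H]2CC[C@H](C(=C)C)[C@@H]2O[Si](C)(C)C(C)(C)C)[C@H]1O[Si](C)(C)C(C)(C)C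
F3 | step 5 | 5-iodopenta-1,2-diene | C=C=CCCI
F4 | step 5 | dimethyl (2S,3R)-2-hydroxy-3-(penta-3,4-dien-1-yl)butanedioate | C=C=CCC[C@H]([C@H](O)C(=O)OC)C(=O)OC
F5 | step 5 | methyl (2R,3S)-3,4-dihydroxy-2-(penta-3,4-dien-1-yl)butanoate | C=C=CCC[C@H]([C@H](O)CO)C(=O)OC
F6 | step 5 | methyl (2R)-2-[(4S)-2,2-dimethyl-1,3-dioxolan-4-yl]hepta-5,6-dienoate | C=C=CCC[C@H]([C@H]1COC(C)(C)O1)C(=O)OC
F7 | step 5 | (2R)-2-[(4S)-2,2-dimethyl-1,3-dioxolan-4-yl]hepta-5,6-dienal | C=C=CCC[C@H]([C@H]1COC(C)(C)O1)C=O
F8 | step 1 | dimethyl (2S,3R)-2-hydroxy-3-(prop-2-en-1-yl)butanedioate | C=CC[C@H]([C@H](O)C(=O)OC)C(=O)OC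
F9 | step 1 | methyl (2R,3S)-2-allyl-3,4-dihydroxybutanoate | C=CC[C@H]([C@H](O)CO)C(=O)OC
F10 | step 1 | methyl (2R)-2-[(4S)-2,2-dimethyl-1,3-dioxolan-4-yl]pent-4-enoate | C=CC[C@H]([C@H]1COC(C)(C)O1)C(=O)OC
F11 | step 1 | methyl (2R)-2-[(4S)-2,2-dimethyl-1,3-dioxolan-4-yl]-5-hydroxypentanoate | OCCC[C@H]([C@H]1COC(C)(C)O1)C(=O)OC
F12 | step 1 | methyl (2R)-2-[(4S)-2,2-dimethyl-1,3-dioxolan-4-yl]-5-oxopentanoate | O=CCC[C@H]([C@H]1COC(C)(C)O1)C(=O)OC
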